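Substrate units are conserved: whatever leaves the solid stands as dissolved substrate, target or side product. So I counted the flow into solution first.

| flask | solid substrate | reagent | remark | time |
|---|---|---|---|---|
| dawn | 5 mM | 1.2 equiv | run made earlier |  |
| summer | 7.5 mM | 1.2 equiv | run made earlier |  |
| flask | 10 mM | 1.20 equiv |  | 2.0 min |

| run | time / min | target / % | dissolved substrate / % |
|---|---|---|---|
| dawn | 0.200 | 1.6 | 14.3 |
| dawn | 0.333 | 3.9 | 19.8 |
| dawn | 0.667 | 10.9 | 25.5 |
| dawn | 1.33 | 24.5 | 27.8 |
| dawn | 2.50 | 36.4 | 6.1 |
| summer | 0.500 | 7.2 | 13.7 |
| summer | 1.00 | 16.0 | 15.9 |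
| summer | 1.33 | 22.4 | 16.7 |
| summer | 2.00 | 34.8 | 17.4 |
| summer | 2.50 | 40.6 | 8.5 |

(scatter of a reading: 0.5 percentage points)

- percent here means solid substrate units held: one side product A or side product B counts as two
- solid substrate is a solid; its amount is given per volume of the solution
- steps thought possible: solid substrate <-> dissolved substrate; dissolved substrate + reagent -> target; 2 dissolved substrate -> side product A; solid substrate + target -> side product B
- at the start none of the solid substrate is in solution
- dissolved substrate means what is dissolved; the solid is not counted in it

- amount of target at 2.0 min, in percent of the solid substrate charged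
- concentration of dissolved substrate in solution at 2.0 min, in percent of saturation

In the summer run, c(dissolved substrate) still stood at 1.30 mM at 2.00 min and had broken by 2.50 min. I read that break as the end of the solid. So 7.5 mM entered at between 3.00 mM min⁻¹ and 3.75 mM min⁻¹. I took the middle, 3.37 mM min⁻¹, as the inflow J, the substrate entering solution per minute while solid stands.

Summer target grew at 1.41 mM min⁻¹ between 1.00 min and 2.00 min. Dividing by the mean concentrations gave k = 0.159 mM⁻¹ min⁻¹. That line met zero at 0.149 min.

I treated the plateau as a quasi-steady state: J = k·c(dissolved substrate)·c(reagent) + g·c(dissolved substrate) squared, with side product A as the other sink. Summer gave g = 1.20 mM⁻¹ min⁻¹.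

The weak link was one J for different charges. So I reforged it on the dawn reading at 1.33 min, with the same J and k, which gave g = 1.20 mM⁻¹ min⁻¹, about the same.

At J the flask's charge lasts 2.96 min, longer than the 2.0 min asked. Reagent loss I took as a correction. The charged 12.0 mM gave c(dissolved substrate) = 1.06 mM, which lowered mean c(reagent) to 9.98 mM. The second pass gave 1.14 mM. Counted from the lag, target came to 33.5 %. I made no estimate of saturation.

The forecast said 32.5 % of target and 20 % of saturation. Of the plateau it said: “This is a steady state, not saturation.” Its target lies 1 percentage point below mine.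

The flask gave 30.9 % of target and 21.4 % of saturation. Solid substrate in the flask stood at 27.6 % at 2.00 min, so 72.4 % had left it, by dissolving or into side product B, a mean of 3.62 mM min⁻¹ against J of 3.37 mM min⁻¹.

    solid substrate ⇌ dissolved substrate, rate k1*(cs1 - [dissolved substrate]) while solid is left; crystals form when [dissolved substrate] > cs1 (solubility = 5.50 mM, k = 0.0130 s⁻¹)
    dissolved substrate + reagent → target (k = 2.70 L mol⁻¹ s⁻¹)
    2 dissolved substrate → side product A (k = 10.0 L mol⁻¹ s⁻¹)
    solid substrate + target → side product B (k = 0.250 L mol⁻¹ s⁻¹)

For the neighbour with 4.80 equiv of reagent, J gives c(dissolved substrate) = 0.415 mM and target 58.6 %. The computed neighbour gave 63.7 %.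

The numbers in the tables stem from a simulated flask for substances that don't exist.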